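The noon run held 1.57 times the free catalyst of the summer run and gave 1.51 times the product at the first reading.

the same everywhere: substrate 20 mM; added ligand 7.6 mM
- summer: partner 21 mM; free catalyst 5.6 mM; run made earlier
- noon: partner 21 mM; free catalyst 8.8 mM; run made earlier
- flask: partner 21.0 mM; free catalyst 4.0 mM

| run | time / min | product / % |
|---|---|---|
| summer | 10.0 | 26.5 |
| summer | 20.0 | 51.5 |
| summer | 30.0 | 68.8 |
| summer | 40.0 | 77.8 |
| summer | 50.0 | 86.4 |
| summer | 60.0 | 91.3 |
| summer | 80.0 | 95.4 |
| noon | 10.0 | 40.1 |
| noon | 20.0 | 68.6 |
| noon | 30.0 | 84.3 |
| noon | 40.0 | 89.8 |
| noon | 50.0 | 95.2 |
| noon | 60.0 | 96.3 |
| noon | 80.0 | 97.3 |

(each reading ± 1 percentage point)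

* apparent order in free catalyst when 50% of the substrate are converted (percent change of the rate of making product for one percent more free catalyst charged)
* apparent order in partner when 50% of the substrate are converted (percent change of the rate of making product for one percent more partner charged)
* factor on the rate of making product when 50% of the substrate are converted if free catalyst is charged twice over

- no earlier run changes the charge of partner; that part of a forecast is a guess

How steeply does the rate follow the catalyst? Those two ratios give us a read order of 0.916, so doubling should give about 1.89. But our flask, at 4.0 mM, lies below both runs, so this is carried outside them.

How can we judge partner, when no run varied it? By what a charge does at fixed conversion. If one partner goes with each substrate, then at 50% conversion partner stands at 11.0 mM from 21.0 mM. Any extra partner charged is still there, so one percent more charge is 1.91 percent more partner present. We call this ratio of charge to partner left the partner lever. With conversion held fixed, we take the order in the charge as the lever times the local order, the order in the partner then present.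

How large is that local order? Partner and substrate fall together, so what the runs show is the sum of the two orders, which reads about one. Our own guess of 0.5 for partner gives 0.955.

The forecast says 0.95 for catalyst, 1.9 for doubling and, lower than our figure, 0.5 for partner: “The split is unknown, and I guess a local partner order of about 0.25”.

The flask gives 1.1, 2.21 and 1.4.

    catalyst intermediate B → spent catalyst (k = 2.40 × 10⁻⁴ /s)
    substrate + catalyst intermediate A → catalyst intermediate B (k = 1.80 /M/s)
    free catalyst + added ligand ⇌ idle complex, settled at all times (K = 94.0 /M)
    catalyst intermediate B → free catalyst + product (k = 0.00750 /s)
    partner + free catalyst → catalyst intermediate A (k = 0.280 /M/s)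

Dividing the flask's order in partner by the lever gives a local order of 0.711, higher than the guessed 0.25. A part of this comes from the added ligand, which holds free catalyst as idle complex, out of reach of partner. The same pairing also holds down this flask's rate at 50% conversion, since without it that rate is 1.40 times the actual one. The same flask without the pairing has an order of 1.2, which the same lever turns into a local order of 0.615.

The readings are simulated from invented constants; the scatter is artificial.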